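Broussoflavonol C carries a 1,1-dimethylallyl group on C8 of ring A, next to the 7-OH, and a prenyl group on C3' of ring B, next to the 4'-OH. Both are read as allyl groups that have migrated from the neighbouring oxygen with inversion, so the C8–C(CH3)2 and C3'–CH2 bonds are cut back to a 7-O-prenyl ether and a 4'-O-(2-methylbut-3-en-2-yl) ether. One thermolysis of this bis-ether, with O3, O5 and O5' masked as MOM ethers and the C2' prenyl group already present, should form both C–C bonds through two ortho-Claisen shifts. The flavonol is assembled from an acetophenone and a benzaldehyde by aldol condensation and oxidative cyclisation.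

Key step: step 13

Remark on the chemistry: the C2' prenyl group is attached by cross-coupling before the tertiary allyl ether is made, because zerovalent palladium ionises aryl 2-methylbut-3-en-2-yl ethers and would scramble or cleave that ether; this costs one protection and one deprotection on ring B.

Step 1
Reactants: 1 2,4,6-trihydroxyacetophenone; 2 1-bromo-3-methylbut-2-ene (prenyl bromide)
Product: 3 1-[2,6-dihydroxy-4-(3-methylbut-2-en-1-yloxy)phenyl]ethanone
Conditions: K2CO3 (1.0 equiv), acetone, 56 °C
Reagents that add atoms: none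
Why: Williamson ether synthesis, in which the 2- and 6-hydroxyls are hydrogen-bonded to the acetyl carbonyl and less acidic, so one equivalent of base and bromide should alkylate the free 4-OH para to the ketone in preference.

Step 2
Reactants: 3 1-[2,6-dihydroxy-4-(3-methylbut-2-en-1-yloxy)phenyl]ethanone
Product: 4 1-[2-hydroxy-6-(methoxymethoxy)-4-(3-methylbut-2-en-1-yloxy)phenyl]ethanone
Conditions: MOMCl (1.1 equiv), i-Pr2NEt, CH2Cl2, 0 °C
Reagents that add atoms: chloromethyl methyl ether (MOMCl), COCCl
Why: MOM ether formation by O-alkylation, in which the two chelated hydroxyls are equivalent and, once one is capped, the other is locked in a strong hydrogen bond to the ketone and resists a second alkylation under amine-base conditions.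

Step 3
Reactants: 5 2-bromo-4,5-dimethoxybenzaldehyde
Product: 6 2-bromo-4,5-dihydroxybenzaldehyde
Conditions: BBr3 (3 equiv), CH2Cl2, −78 °C to rt; then H2O
Reagents that add atoms: none
Why: Lewis-acid ether cleavage (BBr3 demethylation), in which boron binds each methoxy oxygen and bromide removes the methyl group as bromomethane while the aryl bromide and the aldehyde are untouched.

Step 4
Reactants: 6 2-bromo-4,5-dihydroxybenzaldehyde
Product: 7 2-bromo-4,5-bis(methoxymethoxy)benzaldehyde
Conditions: MOMCl (2.5 equiv), i-Pr2NEt, CH2Cl2, 0 °C to rt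
Reagents that add atoms: chloromethyl methyl ether (MOMCl), COCCl
Why: Double O-alkylation to the bis-MOM ether, which masks both acidic phenols so that they can neither protodestannylate the allylstannane nor bind palladium in the next step.

Step 5
Reactants: 7 2-bromo-4,5-bis(methoxymethoxy)benzaldehyde; 8 tributyl(3-methylbut-2-en-1-yl)stannane
Product: 9 4,5-bis(methoxymethoxy)-2-(3-methylbut-2-en-1-yl)benzaldehyde
Conditions: Pd(PPh3)4 (5 mol%), DMF, 90 °C
Reagents that add atoms: none
Why: Stille cross-coupling, in which the aryl bromide activated by the ortho formyl group adds to zerovalent palladium, the prenyl group is transferred from tin and reductive elimination at the unhindered CH2 terminus gives the linear prenyl arene, with no allyl ether yet present for palladium to ionise.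

Step 6
Reactants: 9 4,5-bis(methoxymethoxy)-2-(3-methylbut-2-en-1-yl)benzaldehyde
Product: 10 4,5-dihydroxy-2-(3-methylbut-2-en-1-yl)benzaldehyde
Conditions: HCl (2 M aq.), MeOH, 45 °C
Reagents that add atoms: none
Why: Acid-catalysed acetal methanolysis of both MOM ethers, which is safe here because the prenyl group has no ortho hydroxyl (C3 bears hydrogen) and so cannot close a chroman under the dilute acid.

Step 7
Reactants: 11 2-methylbut-3-en-2-ol
Product: 12 isobutyl 2-methylbut-3-en-2-yl carbonate
Conditions: n-BuLi, THF, 0 °C; then i-BuOCOCl, 0 °C to rt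
Reagents that add atoms: isobutyl chloroformate, CC(C)COC(=O)Cl
Why: Carbonate formation, in which the deprotonated tertiary alcohol is acylated by the chloroformate to give the mixed carbonate that serves as the 1,1-dimethylallyl donor in step 8.

Step 8
Reactants: 10 4,5-dihydroxy-2-(3-methylbut-2-en-1-yl)benzaldehyde; 12 isobutyl 2-methylbut-3-en-2-yl carbonate
Product: 13 5-hydroxy-4-(2-methylbut-3-en-2-yloxy)-2-(3-methylbut-2-en-1-yl)benzaldehyde
Conditions: 12 (1.1 equiv), Pd(PPh3)4 (2 mol%), 4 Å MS, THF, −10 to 0 °C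
Reagents that add atoms: none
Why: Palladium-catalysed decarboxylative allylic etherification (Tsuji–Trost type), in which zerovalent palladium ionises the carbonate to a 1,1-dimethyl-π-allyl complex with loss of CO2, the liberated isobutoxide deprotonates the more acidic 4-OH para to the formyl group, and this phenoxide attacks the more substituted allyl terminus under kinetic control at low temperature to give the tertiary ether.

Step 9
Reactants: 13 5-hydroxy-4-(2-methylbut-3-en-2-yloxy)-2-(3-methylbut-2-en-1-yl)benzaldehyde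
Product: 14 5-(methoxymethoxy)-4-(2-methylbut-3-en-2-yloxy)-2-(3-methylbut-2-en-1-yl)benzaldehyde
Conditions: MOMCl (1.3 equiv), i-Pr2NEt, CH2Cl2, 0 °C to rt
Reagents that add atoms: chloromethyl methyl ether (MOMCl), COCCl
Why: MOM ether formation by O-alkylation of the remaining 5-OH under amine-base conditions that leave the acid-sensitive tertiary allyl ether intact.

Step 10
Reactants: 4 1-[2-hydroxy-6-(methoxymethoxy)-4-(3-methylbut-2-en-1-yloxy)phenyl]ethanone; 14 5-(methoxymethoxy)-4-(2-methylbut-3-en-2-yloxy)-2-(3-methylbut-2-en-1-yl)benzaldehyde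
Product: 15 (2E)-1-[2-hydroxy-6-(methoxymethoxy)-4-(3-methylbut-2-en-1-yloxy)phenyl]-3-[5-(methoxymethoxy)-4-(2-methylbut-3-en-2-yloxy)-2-(3-methylbut-2-en-1-yl)phenyl]prop-2-en-1-one
Conditions: KOH (excess), EtOH, rt
Reagents that add atoms: none
Why: Claisen–Schmidt (crossed aldol) condensation, in which the ketone enolate adds to the non-enolisable aldehyde and E1cB dehydration gives the conjugated enone in the thermodynamically preferred E geometry, while MOM, prenyl and tertiary allyl ethers are stable to KOH at room temperature.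

Step 11
Reactants: 15 (2E)-1-[2-hydroxy-6-(methoxymethoxy)-4-(3-methylbut-2-en-1-yloxy)phenyl]-3-[5-(methoxymethoxy)-4-(2-methylbut-3-en-2-yloxy)-2-(3-methylbut-2-en-1-yl)phenyl]prop-2-en-1-one
Product: 17 3-hydroxy-5-(methoxymethoxy)-2-[5-(methoxymethoxy)-4-(2-methylbut-3-en-2-yloxy)-2-(3-methylbut-2-en-1-yl)phenyl]-7-(3-methylbut-2-en-1-yloxy)-4H-chromen-4-one, via trans-dihydroflavonol 16 (not isolated)
Conditions: H2O2 (30% aq.), NaOH (2 M aq.), MeOH/THF, 0 °C to rt; NH4Cl work-up
Reagents that add atoms: hydrogen peroxide, OO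
Why: Algar–Flynn–Oyamada reaction, in which alkaline H2O2 brings about oxidative cyclisation of the 2'-hydroxychalcone to trans-dihydroflavonol 16 (trans because base equilibrates the C2 aryl and C3 hydroxyl to the diequatorial arrangement) and further peroxide dehydrogenates 16 to the flavonol, the nucleophilic oxidant leaving the isolated alkenes untouched.

Step 12
Reactants: 17 3-hydroxy-5-(methoxymethoxy)-2-[5-(methoxymethoxy)-4-(2-methylbut-3-en-2-yloxy)-2-(3-methylbut-2-en-1-yl)phenyl]-7-(3-methylbut-2-en-1-yloxy)-4H-chromen-4-one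
Product: 18 3,5-bis(methoxymethoxy)-2-[5-(methoxymethoxy)-4-(2-methylbut-3-en-2-yloxy)-2-(3-methylbut-2-en-1-yl)phenyl]-7-(3-methylbut-2-en-1-yloxy)-4H-chromen-4-one
Conditions: MOMCl (1.5 equiv), i-Pr2NEt, CH2Cl2, 0 °C to rt
Reagents that add atoms: chloromethyl methyl ether (MOMCl), COCCl
Why: MOM ether formation by O-alkylation of the 3-hydroxyl, which removes the last acidic hydroxyl before the thermolysis.

Step 13
Reactants: 18 3,5-bis(methoxymethoxy)-2-[5-(methoxymethoxy)-4-(2-methylbut-3-en-2-yloxy)-2-(3-methylbut-2-en-1-yl)phenyl]-7-(3-methylbut-2-en-1-yloxy)-4H-chromen-4-one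
Product: 20 7-hydroxy-2-[4-hydroxy-5-(methoxymethoxy)-2,3-bis(3-methylbut-2-en-1-yl)phenyl]-3,5-bis(methoxymethoxy)-8-(2-methylbut-3-en-2-yl)-4H-chromen-4-one, via ring-B-rearranged phenol 19 (not isolated)
Conditions: PhNEt2 (degassed), Ar, sealed tube, 120 °C; then 195 °C
Reagents that add atoms: none
Why: Two thermal aromatic Claisen ([3,3]-sigmatropic) rearrangements run in one flask, each through a six-membered chair transition state in which the O–C bond breaks as the far allyl carbon bonds to the ortho ring carbon, followed by enolisation of the dienone to the phenol. In the first stage (about 120 °C) the tertiary 4'-O-(2-methylbut-3-en-2-yl) ether delivers its CH2 terminus to C3' and gives phenol 19; in the second stage (about 195 °C) the primary 7-O-prenyl ether delivers its dimethyl-substituted terminus to C8 and creates the quaternary carbon of 20. The closest known reactions are the thermolysis of 7-prenyloxy chromones and coumarins to 7-hydroxy-8-(1,1-dimethylallyl) compounds and of aryl 1,1-dimethylallyl ethers to o-prenylphenols in N,N-dialkylanilines. No ring is closed and no stereocentre is formed. In ring B only C3' can give a stable product, because the other ortho carbon C5' bears the MOM ether and a dienone formed there cannot enolise and reverts. In ring A the shift must go to C8 and not C6: the C7–C8 bond of the benzopyranone has the higher double-bond character and C6 is shielded by the adjacent 5-O-MOM group, while the basic solvent suppresses acid-promoted cyclisation of the new o-allylphenols.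

Step 14
Reactants: 20 7-hydroxy-2-[4-hydroxy-5-(methoxymethoxy)-2,3-bis(3-methylbut-2-en-1-yl)phenyl]-3,5-bis(methoxymethoxy)-8-(2-methylbut-3-en-2-yl)-4H-chromen-4-one
Product: 21 broussoflavonol C, 2-[4,5-dihydroxy-2,3-bis(3-methylbut-2-en-1-yl)phenyl]-3,5,7-trihydroxy-8-(2-methylbut-3-en-2-yl)-4H-chromen-4-one
Conditions: HCl (3 M aq.), MeOH, 45 °C, Ar
Reagents that add atoms: none
Why: Acid-catalysed acetal methanolysis of the three MOM ethers, the 5-O and 3-O acetals next to the C4 carbonyl being the most labile, with dilute acid, moderate temperature and exclusion of air chosen so that the o-prenylphenol of ring B and the o-(1,1-dimethylallyl)phenol of ring A do not cyclise.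

Compound list
1 | 2,4,6-trihydroxyacetophenone | CC(=O)c1c(O)cc(O)cc1O | starting material
2 | 1-bromo-3-methylbut-2-ene (prenyl bromide) | CC(C)=CCBr | starting material
3 | 1-[2,6-dihydroxy-4-(3-methylbut-2-en-1-yloxy)phenyl]ethanone | CC(=O)c1c(O)cc(OCC=C(C)C)cc1O | intermediate
4 | 1-[2-hydroxy-6-(methoxymethoxy)-4-(3-methylbut-2-en-1-yloxy)phenyl]ethanone | CC(=O)c1c(O)cc(OCC=C(C)C)cc1OCOC | intermediate
5 | 2-bromo-4,5-dimethoxybenzaldehyde | COc1cc(Br)c(C=O)cc1OC | starting material
6 | 2-bromo-4,5-dihydroxybenzaldehyde | O=Cc1cc(O)c(O)cc1Br | intermediate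
7 | 2-bromo-4,5-bis(methoxymethoxy)benzaldehyde | COCOc1cc(Br)c(C=O)cc1OCOC | intermediate
8 | tributyl(3-methylbut-2-en-1-yl)stannane | CCCC[Sn](CCCC)(CCCC)CC=C(C)C | starting material
9 | 4,5-bis(methoxymethoxy)-2-(3-methylbut-2-en-1-yl)benzaldehyde | COCOc1cc(CC=C(C)C)c(C=O)cc1OCOC | intermediate
10 | 4,5-dihydroxy-2-(3-methylbut-2-en-1-yl)benzaldehyde | CC(C)=CCc1cc(O)c(O)cc1C=O | intermediate
11 | 2-methylbut-3-en-2-ol | C=CC(C)(C)O | starting material
12 | isobutyl 2-methylbut-3-en-2-yl carbonate | C=CC(C)(C)OC(=O)OCC(C)C | intermediate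
13 | 5-hydroxy-4-(2-methylbut-3-en-2-yloxy)-2-(3-methylbut-2-en-1-yl)benzaldehyde | CC(C)=CCc1cc(OC(C)(C)C=C)c(O)cc1C=O | intermediate
14 | 5-(methoxymethoxy)-4-(2-methylbut-3-en-2-yloxy)-2-(3-methylbut-2-en-1-yl)benzaldehyde | CC(C)=CCc1cc(OC(C)(C)C=C)c(OCOC)cc1C=O | intermediate
15 | (2E)-1-[2-hydroxy-6-(methoxymethoxy)-4-(3-methylbut-2-en-1-yloxy)phenyl]-3-[5-(methoxymethoxy)-4-(2-methylbut-3-en-2-yloxy)-2-(3-methylbut-2-en-1-yl)phenyl]prop-2-en-1-one | COCOc1cc(OCC=C(C)C)cc(O)c1C(=O)/C=C/c1cc(OCOC)c(OC(C)(C)C=C)cc1CC=C(C)C | intermediate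
16 | rac-(2R,3R)-3-hydroxy-5-(methoxymethoxy)-2-[5-(methoxymethoxy)-4-(2-methylbut-3-en-2-yloxy)-2-(3-methylbut-2-en-1-yl)phenyl]-7-(3-methylbut-2-en-1-yloxy)chroman-4-one (trans-dihydroflavonol, racemic; one enantiomer drawn) | C=CC(C)(C)Oc1cc(CC=C(C)C)c(cc1OCOC)[C@@H]2[C@H](C(=O)c3c(OCOC)cc(OCC=C(C)C)cc3O2)O | intermediate
17 | 3-hydroxy-5-(methoxymethoxy)-2-[5-(methoxymethoxy)-4-(2-methylbut-3-en-2-yloxy)-2-(3-methylbut-2-en-1-yl)phenyl]-7-(3-methylbut-2-en-1-yloxy)-4H-chromen-4-one | CC(C)=CCOc1cc(OCOC)c2c(=O)c(O)c(-c3cc(OCOC)c(OC(C)(C)C=C)cc3CC=C(C)C)oc2c1 | intermediate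
18 | 3,5-bis(methoxymethoxy)-2-[5-(methoxymethoxy)-4-(2-methylbut-3-en-2-yloxy)-2-(3-methylbut-2-en-1-yl)phenyl]-7-(3-methylbut-2-en-1-yloxy)-4H-chromen-4-one (bis-ether precursor of the key step) | CC(C)=CCOc1cc(OCOC)c2c(=O)c(OCOC)c(-c3cc(OCOC)c(OC(C)(C)C=C)cc3CC=C(C)C)oc2c1 | intermediate
19 | 2-[4-hydroxy-5-(methoxymethoxy)-2,3-bis(3-methylbut-2-en-1-yl)phenyl]-3,5-bis(methoxymethoxy)-7-(3-methylbut-2-en-1-yloxy)-4H-chromen-4-one (ring-B-rearranged phenol) | CC(C)=CCOc1cc(OCOC)c2c(=O)c(OCOC)c(-c3cc(OCOC)c(O)c(CC=C(C)C)c3CC=C(C)C)oc2c1 | intermediate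
20 | 7-hydroxy-2-[4-hydroxy-5-(methoxymethoxy)-2,3-bis(3-methylbut-2-en-1-yl)phenyl]-3,5-bis(methoxymethoxy)-8-(2-methylbut-3-en-2-yl)-4H-chromen-4-one (3,5,5'-tri-O-MOM broussoflavonol C) | C=CC(C)(C)c1c(O)cc(OCOC)c2c(=O)c(OCOC)c(-c3cc(OCOC)c(O)c(CC=C(C)C)c3CC=C(C)C)oc12 | intermediate
21 | broussoflavonol C, 2-[4,5-dihydroxy-2,3-bis(3-methylbut-2-en-1-yl)phenyl]-3,5,7-trihydroxy-8-(2-methylbut-3-en-2-yl)-4H-chromen-4-one | C=CC(C)(C)c1c(O)cc(O)c2c(=O)c(O)c(-c3cc(O)c(O)c(CC=C(C)C)c3CC=C(C)C)oc12 | target

Total step count: 14.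
Longest linear sequence: 11 steps (5 → 6 → 7 → 9 → 10 → 13 → 14 → 15 → 17 → 18 → 20 → 21; steps 3, 4, 5, 6, 8, 9, 10, 11, 12, 13, 14).

Steps most likely to fail

Step 13 (double Claisen thermolysis). What may go wrong: elimination of isoprene from the tertiary ether once the bath reaches the temperature that the primary ether needs, and thermal follow-up reactions of the two free o-allylphenols (cyclisation onto the side-chain alkene, abnormal Claisen isomerisation) while they are held at that temperature. Fallback: the two shifts are separated and each new phenol is capped as it forms. Setting out from 18, heating in toluene at 110 °C should move only the tertiary ether and give phenol 19, which is now isolated. Ac2O and pyridine at room temperature should give the 4'-O-acetate of phenol 19 F1. Thermolysis of F1 in N,N-diethylaniline containing Ac2O at 195 °C should shift the 7-O-prenyl group to C8 and trap the 7-phenol at once, giving the 7,4'-di-O-acetate of 20 F2. K2CO3 in MeOH at 0 °C then removes both acetates and the route is rejoined at 20.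

Step 11 (Algar–Flynn–Oyamada reaction). What may go wrong: closure through the five-membered mode, by attack of the phenoxide at the α-carbon, to give an aurone; this is a known drift of chalcones with a 6'-alkoxy group and is made more likely here by the ortho-prenyl group that twists ring B. Fallback: the pyranone ring is closed first and C3 is oxygenated afterwards. Setting out from 15, NaOAc in EtOH at 60 °C should close the ring by oxa-Michael addition to the racemic flavanone F3. IBX in DMSO at 65 °C should dehydrogenate it to the flavone F4. Deprotonation at C3 with LiN(iPr)2 in THF at −78 °C and quenching with B(OMe)3 should give the dimethyl flavon-3-ylboronate F5, which is not isolated. H2O2 and AcOH then oxidise the C–B bond and the route is rejoined at 17.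

Step 8 (palladium-catalysed tertiary etherification). What may go wrong: re-ionisation of the product by zerovalent palladium, since the formyl-substituted phenoxide is a good leaving group, with drift to the linear prenyl ether, or etherification at the 5-OH. Fallback: the tertiary ether is made in two stages through the alkyne. Setting out from 10, 3-chloro-3-methylbut-1-yne, DBU and catalytic CuCl2 in MeCN at 0 °C should alkylate the more acidic 4-OH and give the propargylic ether 5-hydroxy-4-(2-methylbut-3-yn-2-yloxy)-2-(3-methylbut-2-en-1-yl)benzaldehyde F6. Semihydrogenation (H2, Pd/CaCO3 poisoned with Pb(OAc)2, quinoline, EtOAc, rt) should reduce the alkyne to the vinyl group and the route is rejoined at 13.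

Further compounds
F1 | step 13 | 4'-O-acetate of phenol 19, 2-[4-acetoxy-5-(methoxymethoxy)-2,3-bis(3-methylbut-2-en-1-yl)phenyl]-3,5-bis(methoxymethoxy)-7-(3-methylbut-2-en-1-yloxy)-4H-chromen-4-one | CC(C)=CCOc1cc(OCOC)c2c(=O)c(OCOC)c(-c3cc(OCOC)c(OC(C)=O)c(CC=C(C)C)c3CC=C(C)C)oc2c1
F2 | step 13 | 7,4'-di-O-acetate of 20, 7-acetoxy-2-[4-acetoxy-5-(methoxymethoxy)-2,3-bis(3-methylbut-2-en-1-yl)phenyl]-3,5-bis(methoxymethoxy)-8-(2-methylbut-3-en-2-yl)-4H-chromen-4-one | C=CC(C)(C)c1c(OC(C)=O)cc(OCOC)c2c(=O)c(OCOC)c(-c3cc(OCOC)c(OC(C)=O)c(CC=C(C)C)c3CC=C(C)C)oc12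
F3 | step 11 | racemic flavanone, 5-(methoxymethoxy)-2-[5-(methoxymethoxy)-4-(2-methylbut-3-en-2-yloxy)-2-(3-methylbut-2-en-1-yl)phenyl]-7-(3-methylbut-2-en-1-yloxy)chroman-4-one | CC(C)=CCOc1cc(OCOC)c2C(=O)CC(c3cc(OCOC)c(OC(C)(C)C=C)cc3CC=C(C)C)Oc2c1
F4 | step 11 | flavone, 5-(methoxymethoxy)-2-[5-(methoxymethoxy)-4-(2-methylbut-3-en-2-yloxy)-2-(3-methylbut-2-en-1-yl)phenyl]-7-(3-methylbut-2-en-1-yloxy)-4H-chromen-4-one | CC(C)=CCOc1cc(OCOC)c2c(=O)cc(-c3cc(OCOC)c(OC(C)(C)C=C)cc3CC=C(C)C)oc2c1
F5 | step 11 | dimethyl flavon-3-ylboronate derived from F4 | CC(C)=CCOc1cc(OCOC)c2c(=O)c(B(OC)OC)c(-c3cc(OCOC)c(OC(C)(C)C=C)cc3CC=C(C)C)oc2c1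
F6 | step 8 | 5-hydroxy-4-(2-methylbut-3-yn-2-yloxy)-2-(3-methylbut-2-en-1-yl)benzaldehyde | CC(C)=CCc1cc(OC(C)(C)C#C)c(O)cc1C=O
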